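**Retrosynthetic overview**
1. Target 13 ⇐ isopropyl ester 12 (selective saponification) ⇐ acetoxy ketone 11 (Baeyer–Villiger). The side-chain acid stays masked as an isopropyl ketone until the tertiary acetate is in place, so it cannot lactonise onto C8.
2. Key disconnection: the C8–O bond of the tertiary acetate. 11 ⇐ exocyclic alkene 7 by a radical Markovnikov hydroacetoxylation (O2 capture at C8 from the α face, acetylation on the peroxide, removal of one oxygen).
3. 7 ⇐ enal 3 by reductive 1,3-transposition; the C14 aldehyde carbon becomes the exocyclic methylene and later the 8β-methyl.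
4. 3 ⇐ abietic acid 1 by oxidative cleavage of C13=C14. No ring is formed: rings A and B and the C4, C5, C9 and C10 stereocentres come from 1, ring C is opened, and only C8 is set in the route.

Assumption: terpenoid numbering with α/β face descriptors is used (abietane for 1–11, labdane for 12 and 13; C18 is the 4α-carboxyl), and commercial abietic acid is recrystallised once before use.

**Step 1**
Reactants: 1 abietic acid (abieta-7,13-dien-18-oic acid)
Product: 3 13,14-dioxo-13,14-secoabiet-7-en-18-oic acid, via diol 2 (not isolated)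
Conditions: OsO4 (2 mol %), NaIO4 (4 equiv), 2,6-lutidine (2 equiv), dioxane/H2O 3:1, rt
Reagents that add atoms: osmium tetroxide, O=[Os](=O)(=O)=O; sodium periodate, [Na+].[O-]I(=O)(=O)=O
Why: Lemieux–Johnson oxidation, in which OsO4 is expected to osmylate only the isopropyl-bearing C13=C14 bond (the classical site of glycol formation in abietic acid), periodate cleaves the cis-diol at once, and the resulting enal C7=C8 bond is too electron-poor and hindered to react further; no stereocentre is made and C4, C5, C9 and C10 are untouched.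

**Step 2**
Reactants: 3 13,14-dioxo-13,14-secoabiet-7-en-18-oic acid
Product: 7 13-oxo-13,14-secoabiet-8(14)-en-18-oic acid, via tosylhydrazone 4 (not isolated), via allyl tosylhydrazine 5 (not isolated), via allyl diazene 6 (not isolated)
Conditions: TsNHNH2 (1.05 equiv), CHCl3, rt; then catecholborane (3.5 equiv), 0 °C to rt; then NaOAc·3H2O, reflux
Reagents that add atoms: none
Why: Kabalka-type reductive 1,3-transposition of an enal tosylhydrazone (a Wolff–Kishner variant), in which the aldehyde condenses far faster than the α-branched ketone, hydride adds to C=N, acetate-induced loss of sulfinate gives the allyl diazene, and retro-ene loss of N2 delivers hydrogen to C7 and moves the double bond to the exocyclic C8=C14 position; no stereocentre is formed.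

**Step 3**
Reactants: 7 13-oxo-13,14-secoabiet-8(14)-en-18-oic acid
Product: 11 8α-acetoxy-13-oxo-13,14-secoabietan-18-oic acid, via silyl peroxide 8 (not isolated), via hydroperoxide 9 (not isolated), via peracetate 10 (not isolated)
Conditions: Co(C11H19O2)2 [bis(2,2,6,6-tetramethylheptane-3,5-dionato)cobalt] (10 mol %), Et3SiH, O2 (1 atm), ClCH2CH2Cl, rt; then HF·pyridine, pyridine, Ac2O, DMAP (cat.), 0 °C; then PPh3, Ar, 40 °C
Reagents that add atoms: dioxygen, O=O; acetic anhydride, CC(=O)OC(C)=O
Why: Proposed new method: a radical Markovnikov hydroacetoxylation by peroxide relay, in which cobalt-hydride hydrogen-atom transfer to the CH2 terminus gives the tertiary C8 radical, O2 captures it from the α face (trans to the axial C10 methyl, so oxygen becomes equatorial 8α and the new methyl axial 8β) and the silane closes the cycle as silyl peroxide 8; fluoride frees hydroperoxide 9, whose unhindered terminal oxygen is acetylated to peracetate 10, and PPh3 then attacks the acyl-bearing peroxide oxygen so that the tertiary alkoxide released in the ion pair is acetylated by the acetoxyphosphonium ion, removing one oxygen as Ph3PO without breaking the C8–O bond (retention) and without a C8 cation that the δ-keto group would trap as a cyclic enol ether; the closest known reactions are the Isayama–Mukaiyama hydroperoxysilylation of alkenes and the phosphine deoxygenation of tert-butyl peresters to tert-butyl esters, which have not been combined into a hydroacetoxylation or applied to a hindered tertiary centre of this kind.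

**Step 4**
Reactants: 11 8α-acetoxy-13-oxo-13,14-secoabietan-18-oic acid
Product: 12 13-isopropyl hydrogen 8α-acetoxy-14,15,16-trinorlabdane-13,18-dioate
Conditions: mCPBA (2.5 equiv), CH2Cl2, rt, 36 h
Reagents that add atoms: mCPBA (3-chloroperoxybenzoic acid), OOC(=O)c1cccc(Cl)c1
Why: Baeyer–Villiger oxidation, in which the secondary isopropyl group migrates in preference to the primary C12 methylene of the Criegee intermediate to give the isopropyl ester, while the tertiary acetate, the acid and all stereocentres are inert to the peracid.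

**Step 5**
Reactants: 12 13-isopropyl hydrogen 8α-acetoxy-14,15,16-trinorlabdane-13,18-dioate
Product: 13 8α-acetoxy-14,15,16-trinorlabdane-13,18-dioic acid
Conditions: LiOH·H2O (3.2 equiv), THF/H2O 3:1, 0 °C to rt; then 1 M HCl to pH 3
Reagents that add atoms: lithium hydroxide monohydrate, [Li+].[OH-].O
Why: Rate-selective saponification (BAc2), in which the unhindered isopropyl ester should be hydrolysed roughly two orders of magnitude faster than the tertiary acetate, whose alkoxy carbon is quaternary and flanked by C9 and the axial methyl; the C18 acid is present as its carboxylate and no stereocentre is touched.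

**Compound list**
1 | abietic acid (abieta-7,13-dien-18-oic acid; 4α-CO2H, 5α-H, 9α-H, 10β-CH3) | CC(C)C1=CC2=CC[C@@H]3[C@](C)(CCC[C@@]3(C)C(=O)O)[C@H]2CC1 | starting material
2 | 13,14-dihydroxyabiet-7-en-18-oic acid (cis-diol, drawn 13β,14β; both carbinol centres are destroyed in the same flask) | CC(C)[C@]1(O)[C@@H](O)C2=CC[C@@H]3[C@](C)(CCC[C@@]3(C)C(=O)O)[C@H]2CC1 | intermediate
3 | 13,14-dioxo-13,14-secoabiet-7-en-18-oic acid (C14 formyl on C8 of the C7=C8 alkene; C13 isopropyl ketone on the 9β side chain) | O=CC1=CC[C@@H]2[C@](C)(CCC[C@@]2(C)C(=O)O)[C@H]1CCC(=O)C(C)C | intermediate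
4 | (E)-tosylhydrazone of 3 at C14 | Cc1ccc(cc1)S(=O)(=O)N/N=C/C1=CC[C@@H]2[C@](C)(CCC[C@@]2(C)C(=O)O)[C@H]1CCC(=O)C(C)C | intermediate
5 | allyl tosylhydrazine (hydride adduct of 4, C14H2–NH–NHTs; boron-bound until the acetate hydrate is added) | Cc1ccc(cc1)S(=O)(=O)NNCC1=CC[C@@H]2[C@](C)(CCC[C@@]2(C)C(=O)O)[C@H]1CCC(=O)C(C)C | intermediate
6 | allyl diazene (C7=C8–C14H2–N=NH) | N=NCC1=CC[C@@H]2[C@](C)(CCC[C@@]2(C)C(=O)O)[C@H]1CCC(=O)C(C)C | intermediate
7 | 13-oxo-13,14-secoabiet-8(14)-en-18-oic acid (exocyclic methylene on C8) | C=C1CC[C@@H]2[C@](C)(CCC[C@@]2(C)C(=O)O)[C@H]1CCC(=O)C(C)C | intermediate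
8 | 8α-(triethylsilylperoxy)-13-oxo-13,14-secoabietan-18-oic acid (8β-CH3) | CC[Si](CC)(CC)OO[C@]1(C)CC[C@@H]2[C@](C)(CCC[C@@]2(C)C(=O)O)[C@H]1CCC(=O)C(C)C | intermediate
9 | 8α-hydroperoxy-13-oxo-13,14-secoabietan-18-oic acid | OO[C@]1(C)CC[C@@H]2[C@](C)(CCC[C@@]2(C)C(=O)O)[C@H]1CCC(=O)C(C)C | intermediate
10 | 8α-(acetylperoxy)-13-oxo-13,14-secoabietan-18-oic acid | CC(=O)OO[C@]1(C)CC[C@@H]2[C@](C)(CCC[C@@]2(C)C(=O)O)[C@H]1CCC(=O)C(C)C | intermediate
11 | 8α-acetoxy-13-oxo-13,14-secoabietan-18-oic acid (8α-OAc equatorial, 8β-CH3 axial) | CC(=O)O[C@]1(C)CC[C@@H]2[C@](C)(CCC[C@@]2(C)C(=O)O)[C@H]1CCC(=O)C(C)C | intermediate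
12 | 13-isopropyl hydrogen 8α-acetoxy-14,15,16-trinorlabdane-13,18-dioate (side-chain isopropyl ester, C18 acid free) | CC(=O)O[C@]1(C)CC[C@@H]2[C@](C)(CCC[C@@]2(C)C(=O)O)[C@H]1CCC(=O)OC(C)C | intermediate
13 | 8α-acetoxy-14,15,16-trinorlabdane-13,18-dioic acid (CNP0196050.1) | CC(=O)O[C@]1(C)CC[C@@H]2[C@](C)(CCC[C@@]2(C)C(=O)O)[C@H]1CCC(=O)O | target

**Step count and risks**
Total steps: 5. Longest linear sequence: 5.

Three steps most likely to fail:

Step 3 (the proposed new method). The α-face preference in the O2 capture may be modest, the hydroperoxide may be reduced to the alcohol before it is acetylated, and the peracetate could undergo Criegee rearrangement on warming. The fallback uses known chemistry and sets out from 7. Mukaiyama hydration (Mn(C11H19O2)3, tris(2,2,6,6-tetramethylheptane-3,5-dionato)manganese, cat., PhSiH3, O2, iPrOH, rt) gives 8α-hydroxy-13-oxo-13,14-secoabietan-18-oic acid F3. The hindered tertiary alcohol is then acetylated classically (AcCl, N,N-dimethylaniline, CH2Cl2, reflux, aqueous work-up), which returns to the route at 11.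

Step 2. Catecholborane may partly reduce the isopropyl ketone, and the free acid consumes reagent. The fallback sets out from 3. Aldehyde-selective 1,2-reduction (NaBH4, MeOH/CH2Cl2, −78 °C) gives 14-hydroxy-13-oxo-13,14-secoabiet-7-en-18-oic acid F1. Acetylation (Ac2O, pyridine, DMAP, aqueous pyridine quench) gives 14-acetoxy-13-oxo-13,14-secoabiet-7-en-18-oic acid F2. Tsuji–Mandai formate hydrogenolysis (Pd(OAc)2 5 mol %, PBu3, HCO2NH4, dioxane, 100 °C) delivers hydride from the π-allylpalladium formate to the more substituted terminus C7 and gives the exocyclic alkene, returning to the route at 7.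

Step 5. Any loss of the tertiary acetate would lead to the δ-lactone. The fallback sets out from 12 and replaces steric rate control by enzyme control: Candida rugosa lipase or pig liver esterase in pH 7.5 phosphate buffer with acetone cosolvent at 30 °C, which does not accept esters of tertiary alcohols. It returns to the route at 13 and makes no new compound (F0).

**Further compounds**
F1 | step 2 | 14-hydroxy-13-oxo-13,14-secoabiet-7-en-18-oic acid | OCC1=CC[C@@H]2[C@](C)(CCC[C@@]2(C)C(=O)O)[C@H]1CCC(=O)C(C)C
F2 | step 2 | 14-acetoxy-13-oxo-13,14-secoabiet-7-en-18-oic acid | CC(=O)OCC1=CC[C@@H]2[C@](C)(CCC[C@@]2(C)C(=O)O)[C@H]1CCC(=O)C(C)C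
F3 | step 3 | 8α-hydroxy-13-oxo-13,14-secoabietan-18-oic acid | O[C@]1(C)CC[C@@H]2[C@](C)(CCC[C@@]2(C)C(=O)O)[C@H]1CCC(=O)C(C)C
F0 | step 5 | none | none
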